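| setting | south | south-east | south-west | north-east | birch | cedar | elm | larch | maple |
|---|---|---|---|---|---|---|---|---|---|
| starting material | 11 mM | 11 mM | 11 mM | 22 mM | 11 mM | 11 mM (in portions, 5, over 2.5 d) | 11 mM (fed, over 15 h) | 11 mM | 11 mM (fed, over 2.5 d) |
| reagent | 1.2 equiv | 1.2 equiv | 1.2 equiv | 1.2 equiv | 1.20 equiv | 1.20 equiv | 1.20 equiv | 1.20 equiv (fed, over 2.5 d) | 1.20 equiv |
| second substrate | 5 equiv | 3.4 equiv | 7.5 equiv | 5 equiv | 5.00 equiv | 5.00 equiv | 5.00 equiv | 5.00 equiv | 5.00 equiv |
| remark | run made earlier | run made earlier | run made earlier | run made earlier | everything together at the start | first portion at the start, last at 2.5 d | all else is in the flask from the start; the feed brings no volume worth counting | all else is in the flask from the start; the feed brings no volume worth counting | all else is in the flask from the start; the feed brings no volume worth counting |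
| time |  |  |  |  | 4.0 d | 4.0 d | 4.0 d | 4.0 d | 4.0 d |

- south (time / d: side product / %, target / %, starting material / %): 0.208: 2.0, 19.8, 78.2; 0.625: 4.7, 10.4, 84.6; 1.04: 6.9, 10.3, 83.8; 1.67: 9.2, 8.8, 81.9; 2.50: 12.8, 8.9, 78.0; 3.00: 14.8, 8.8, 76.6; 4.00: 18.5, 8.1, 73.3
- south-east (time / d: side product / %, target / %, starting material / %): 0.333: 2.6, 20.7, 76.3; 0.500: 4.2, 16.8, 79.0; 0.833: 7.0, 13.7, 79.5; 1.04: 7.8, 14.2, 78.5; 1.67: 11.8, 13.0, 75.2; 2.50: 16.4, 12.2, 72.2; 4.00: 22.5, 10.9, 66.7
- south-west (time / d: side product / %, target / %, starting material / %): 0.333: 2.7, 9.5, 87.9; 0.500: 3.2, 7.1, 89.6; 0.833: 4.4, 7.2, 89.2; 1.04: 5.4, 6.8, 87.8; 1.67: 7.3, 6.9, 87.1; 2.50: 10.0, 6.0, 83.8; 4.00: 14.2, 5.8, 80.1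
- north-east (time / d: side product / %, target / %, starting material / %): 0.833: 10.8, 9.7, 79.9; 1.67: 17.2, 8.8, 75.0; 2.50: 23.5, 7.3, 69.4; 3.00: 26.4, 7.1, 67.5; 4.00: 31.0, 6.4, 62.3

(scatter of a reading: 0.3 percentage points)

- a species is counted by the starting material in it: one side product counts as two
- a reading or a percentage of target counts all its forms, free or not

1. the flask that comes out highest in amount of side product, in percent of the starting material charged, or "all alike" when all lie within 1.5 percentage points (birch / cedar / elm / larch / maple / all alike)
2. side product at the end, in percent of the starting material charged, birch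
3. side product at the end, in percent of the starting material charged, cedar
4. side product at the end, in percent of the starting material charged, elm
5. side product at the end, in percent of the starting material charged, larch
6. side product at the end, in percent of the starting material charged, maple

Over 4.00 d south reaches 73.3 % starting material, 8.1 % target and 18.5 % side product, and I call starting material plus target the pool. I work with the fraction of the pool left, not the side product made. If the pool decays by second order, the reciprocal of that fraction climbs in a straight line from one. Read from the last south reading, its slope is 0.0567 d⁻¹: this is the loss constant, the daily rise of that reciprocal for a full pool at these charges. North-east tests it. If I take the slope to scale with the concentration, which is twice that of south, I get 31.2 % side product, and the run reads 31.0 %.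

In my reckoning a feed of starting material counts by the square of the fraction already in, so a steady feed of it counts for a third of its length. That leaves maple 2.33 d of full pool and elm 3.58 d. My reckoning gives maple 11.7 % and elm 16.9 %. Birch repeats south, and the constant tells me nothing about larch, whose feed is reagent.

The forecast names birch highest, with 18.5 % there, 10.6 % for cedar, 16 % for elm, 13 % for larch and 11.1 % for maple: “Feeding starting material keeps the pool small early”. My maple stands 0.60 percentage points higher.

    starting material + reagent ⇌ target (K = 140 M⁻¹, k = 1.90 M⁻¹ min⁻¹)
    second substrate + reagent ⇌ second product (K = 320 M⁻¹, k = 0.290 M⁻¹ min⁻¹)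
    reagent + target ⇌ idle adduct, settled at all times (K = 110 M⁻¹)
    starting material + target → side product (k = 0.0200 M⁻¹ min⁻¹)

Birch comes out highest at 18.6 %, with elm 16.0 %, larch 15.0 %, maple 11.1 % and cedar 10.8 %. Cedar, restarted from 3.94 % at 2.50 d with its last portion going in, reckons by the constant to 11.2 %. At 4.00 d the idle adduct in birch holds 0.598 %, counted within the 8.04 % of target. Birch has not come to rest: the constant gives 69.4 % side product at 40.0 d, and the flask then holds 65.7 %, with starting material down from 73.4 % to 31.6 %.

Readings and results stem from a simulated flask from invented constants; noise was put on by code.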